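Free catalyst is what has to be counted in these four flasks.

the same everywhere: free catalyst 0.2 mol%; impurity 1.1 µM

| flask | starting material | reagent | time | remark |
|---|---|---|---|---|
| winter | 2.0 mM (fed, over 1.00 min) | 1.20 equiv | 1.0 min | all but starting material at the start; starting material goes in evenly over 1.00 min, the run ends at 1.0 min |
| spring | 2.0 mM | 1.20 equiv | 1.0 min | a closed flask charged with all of it at once and left for 1.0 min |
| midnight | 2.0 mM | 1.20 equiv |  | one stirred flow tank at steady state, fed with the mixture as stated, mean residence time 1.0 min |
| autumn | 2.0 mM | 1.20 equiv (fed, over 1.00 min) | 1.0 min | a stirred flask in which reagent is dosed at a steady rate over 1.00 min without added volume, worked up at 1.0 min |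

    starting material + free catalyst → catalyst intermediate A (k1 = 28000 /M/s)
    catalyst intermediate A ⇌ catalyst intermediate B (K2 = 0.26, k2 = 1080 /s)
    reagent + catalyst intermediate B → catalyst intermediate C (k3 = 3.95 × 10⁵ /M/s)
    catalyst intermediate C ⇌ free catalyst + target (K4 = 4.3 × 10⁻⁴ M, k4 = 525 /s)
    free catalyst + impurity → spent catalyst (k5 = 2.47 × 10⁶ /M/s)

- the set-up with the highest amount of target at the outlet or at the end, in percent of the starting material put in ("none" if the first two lie within 2 percentage points) (winter / spring / midnight / autumn / none)
- amount of target at the outlet or at the end, in percent of the starting material put in, winter
- amount of target at the outlet or at the end, in percent of the starting material put in, spring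
- amount of target at the outlet or at the end, in percent of the starting material put in, midnight
- amount of target at the outlet or at the end, in percent of the starting material put in, autumn

- the stated concentrations are those of everything mixed, before any reaction; amounts are the same in each set-up
- the feed brings no volume worth counting
- run time (winter): 1.0 min

In the first instants of spring, starting material takes up free catalyst 21 times as fast as impurity does. That capture returns the catalyst after a turn of the round, whereas poisoning removes it for good. The charge of catalyst is 4.00 µM, and the charge of impurity, 1.1 µM, is less than that, so the reckoning counts live catalyst, the catalyst charged minus the impurity charged: 2.90 µM. Reckoned with all live catalyst free, impurity has a half-life of about 0.0968 s, far shorter than the run, so the reckoning takes the loss as immediate.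

At the full charge of starting material, capture has a pseudo-first-order constant of 56.0 /s on free catalyst, which is less than 1080 /s for step 2, 525 /s for the release of target and 246 /s for the passage of catalyst intermediate A through catalyst intermediate B to reagent at its full charge. The reckoning therefore takes capture as the rate-limiting step and the release of target as an equilibrium. With intermediates A and B neglected, [free catalyst] = live catalyst / (one + [target]/0.43 mM). At half conversion, [target] exceeds that constant, so catalyst intermediate C is the resting state and free catalyst is 30.1 % of live catalyst.

Towards the end of spring, the rate falls on two counts, with less starting material and less free catalyst. Take load = [starting material] at the start / 0.43 mM, here 4.65, and clock = k1 × live catalyst × time, here 4.87. Integration gives clock = (one + load) × ln(1/(one − conversion)) − load × conversion. For spring this gives 77.7 %. The tank balance, clock × (one − conversion) = conversion × (one + load × conversion), gives 57.1 % for midnight, less than for spring. The two dosed flasks are not reckoned here.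

The forecast gives 53 % for winter, 75 % for spring, 55 % for midnight and 65 % for autumn, with spring best, the catalyst being “held back mainly by target rebinding it as intermediate C”. Its spring figure lies 2.7 percentage points below this reckoning and its midnight figure 2.1 points below.

The simulation gives 53.1 % for winter, 75.3 % for spring, 55.6 % for midnight and 66.5 % for autumn, and spring is best. In spring at 1.00 min, spent catalyst stands at 27.5 % of the catalyst charged. Live catalyst was reckoned at 72.5 % of the charge, and the four working forms in that flask add up to 72.5 %.

With 1.90 µM of impurity in the spring flask, live catalyst drops to 2.10 µM and the clock to 3.53, so the rule gives 69.9 %. That flask gives 67.0 %.

The numbers of this flask are assumed, and the outcome is calculated.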